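## Structural features

The target is a chalcone: a 4-hydroxyphenyl ring (ring B) is joined through an (E)-propenone bridge to C8 of a chroman, whose benzene ring (ring A) is fused to a dihydropyran ring. Ring A carries four contiguous substituents: the enone carbonyl on C8, the ether oxygen O1 on C8a, the C4 methylene on C4a and a methoxy group on C5. The pyran ring holds a quaternary gem-dimethyl ether carbon (C2) and the only stereocentre, the (S)-configured secondary carbinol C3. C3 lies between C2 and the benzylic CH2 (C4), so no neighbouring stereocentre can relay its configuration, and it must be set by a reagent or catalyst. The fragile parts are the enone (a Michael acceptor, sensitive to peroxide and light), the free phenol, the electron-rich aryl ketone (open to Baeyer–Villiger oxidation and to electrophiles at C6) and the β-oxygenated tertiary aryl ether, which can ionise at C2 under strong acid. The real difficulty is to place one oxygen of defined configuration on C3 and none on C4, next to a quaternary centre; the chalcone itself is routine. The key step exploits the fact that O1–C8a–C4a–C4 is a latent ortho-quinone methide whose oxygen sits next to the acetyl-bearing C8, so that O1 and the acetyl oxygen form a two-point binding site for a chiral Lewis acid. C3–C2 then maps onto a 2-methylpropenyl unit in which silicon stands in for the C3 hydroxyl.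

## Logic of the disconnections

14 is cut first at the enone Cα=Cβ bond, giving 12 and 13. An aldol-type condensation is the most reliable way to make an aryl enone, and the cut removes ring B and the most fragile group in one move. The forward step must work in base on an aldehyde that is deactivated as its phenoxide, without protecting either hydroxyl, and it must come after every oxidative step because the enone would not survive peroxide.

12 is traced back to 10 by exchanging the C3–O bond for a C3–Si bond. With silicon on C3, that carbon can act as the nucleophilic end of an alkene during ring formation; an enol ether would put the oxygen on C2 instead. The gain is a robust, non-coordinating placeholder for the hydroxyl. The forward oxidation must proceed with retention at C3, must spare the aryl ketone and ring A, and must not trigger β-elimination of the β-silyl ether (through 11).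

10 is cut at C4–C3 and O1–C2, giving 4 and 8 by way of 9. This removes the pyran ring, the stereocentre and the quaternary ether carbon together and leads back to two achiral pieces. The forward step needs a Lewis acid that releases 9 from 4 and holds it through O1 and the acetyl oxygen, regiocontrol from silicon, control of the alkene face by the ligand, and ring closure faster than loss of silicon. To help this, 4 keeps a free phenol and an acetate leaving group that departs as weakly nucleophilic acetic acid. The hindered dimethylphenylsilyl group of 8 is retained, 8 is used in excess, and 4 is added slowly.

8 is cut at the Si–C(sp2) bond, giving 5 and 6 by way of 7. Both are commercial, and the alkene has no geometry to control. The forward step is a routine silylation of an alkenyl Grignard reagent.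

4 is traced back through 3 and 2 to 1 by cutting the C4a–C4 bond (aryl–CH2). 1 already has ring A with the acetyl, hydroxyl and methoxy groups in the right places, so only one carbon has to be added. The forward sequence demands aminomethylation at the position between the hydroxyl and the methoxy group, exchange of nitrogen for acetate, and cleavage of the phenolic acetate alone without releasing the quinone methide early.

## Other disconnections considered

Alternative 1: The cut runs through both bonds of the ketone carbon, C8–C(=O) and C(=O)–Cα. In the forward direction a Pd(OAc)2/bidentate phosphine catalyst with triethylamine would join three components: the aryl bromide (S)-8-bromo-5-methoxy-2,2-dimethylchroman-3-yl acetate A1, 4-acetoxystyrene A2 and carbon monoxide A3. Zerovalent palladium adds into the C8–Br bond of A1, A3 inserts, A2 inserts into the aroyl–palladium bond, and syn β-hydride elimination gives the E-enone (S,E)-4-[3-(3-acetoxy-5-methoxy-2,2-dimethylchroman-8-yl)-3-oxoprop-1-enyl]phenyl acetate A4. No ring is formed. Mild methanolysis of both acetates of A4 would then give 14.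
- In its favour: it is convergent and makes the enone under weakly basic, non-aldol conditions, so the deactivated aldehyde of step 7 is avoided. On this point it is the equal of the chosen plan or better.
- Against it: A1 already contains the chroman and the C3 stereocentre, so the hard part is untouched and still needs its own asymmetric synthesis. A1 also lacks the acetyl group that makes 9 a two-point ligand, so step 5 could not be reused for it.
- Further risks: the electron-rich ortho-alkoxy aryl bromide A1 should add slowly to palladium, and direct Heck coupling of A1 with A2 without uptake of A3 would compete.
- Comparison: the organopalladium steps are well understood, which is an advantage over the untested step 5 for that one bond. On step economy it replaces one condensation by bromination, two acetylations, the carbonylation to A4 and deacetylation, so it would be longer.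

Alternative 2: Here ring A itself is taken apart at C8a–C4a, C5–C6 and C8a–C8. Irradiation of the diazo ketone (S,E)-5-(tert-butyldimethylsilyloxy)-1-diazohex-3-en-2-one A5 would give a vinylketene by Wolff rearrangement. This would add the methoxyalkyne (S)-4-(3-methoxyprop-2-ynyl)-2,2,5,5-tetramethyl-1,3-dioxolane A6 in a [2+2] sense. Opening of the cyclobutenone and 6π closure would then give the phenol 6-[(S)-1-(tert-butyldimethylsilyloxy)ethyl]-3-methoxy-2-{[(S)-2,2,5,5-tetramethyl-1,3-dioxolan-4-yl]methyl}phenol A7.
- In its favour: the polarity of the ynol ether A6 fixes where every substituent of ring A ends up in A7, so there is no question of where an electrophile enters an arene. On this point it is better than the chosen plan, whose step 1 depends on aromatic regioselectivity. The benzannulation type is also known, so on precedent it is better than step 5.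
- Against it: ring A with the right oxygen pattern can be bought as 1, so building it is a poor use of steps. A5 and A6 are each several steps away and delicate. The silyloxyethyl stereocentre of A7 is made only to be oxidised to the ketone later.
- From A7, acetonide removal, closure of the pyran ring at the tertiary carbon, desilylation, oxidation and the condensation all remain. The C3 centre still needs an asymmetric step earlier on, in the synthesis of A6.
- Comparison: it solves the substitution pattern of ring A, which the chosen plan simply inherits from 1. Mechanistically it is a pericyclic cascade with known regiochemistry, against a Lewis acid cycloaddition that rests on the β-silicon effect. On step economy it would need well over ten steps against seven.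

Alternative 3: The carbinol is traced back to a cis-epoxide across C3=C4 of the chromene 1-(5-methoxy-2,2-dimethyl-2H-chromen-8-yl)ethanone A8, with an extra oxygen placed temporarily on C4. A chiral (salen)MnCl complex with aqueous hypochlorite as terminal oxidant would transfer one oxygen atom to the alkene of A8, giving (3S,4S)-8-acetyl-3,4-epoxy-5-methoxy-2,2-dimethylchroman A9. Regioselective reductive cleavage of the benzylic C4–O bond of A9 would then give 12, and step 7 would finish the synthesis.
- In its favour: 2,2-dimethylchromenes are among the best substrates for this epoxidation. A8 should be available from 1 in two steps by O-propargylation and thermal rearrangement, which can only reach the one free ortho position. That makes five steps in all, so in step count and in precedent this alternative is better than the chosen plan.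
- Against it: oxygen is put on C4 only to be removed, and the removal from A9 must distinguish the benzylic C–O bond from the aryl ketone. Alkaline hypochlorite is a risk for a methyl ketone (haloform cleavage) and for C6 of ring A (chlorination), so a low-temperature peracid variant might be needed. Ring and stereocentre are made in separate steps.
- Comparison: both plans start from 1 and share 12 and step 7. The chosen plan makes the ring and the stereocentre together, places the heteroatom on C3 only and avoids a redox detour at C4. It pays for this with an untested step and a delicate C–Si oxidation, which is why the chemistry of this alternative, through A8 and A9, is kept as the fallback for step 5.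

Key step: step 5

Remark on the chemistry (assumption): the sense of induction of the ligand in step 5 cannot be derived from precedent. The route is written for the ligand enantiomer that is found to give the (S)-product.

## Route

Step 1
Reactants: 1 paeonol, 1-(2-hydroxy-4-methoxyphenyl)ethanone
Product: 2 1-{3-[(dimethylamino)methyl]-2-hydroxy-4-methoxyphenyl}ethanone
Conditions: Me2NH (40% aq.), CH2O (37% aq.), EtOH, reflux
Reagents that add atoms: formaldehyde, C=O; dimethylamine, CNC
Why: Phenolic Mannich reaction: the iminium ion from CH2O and Me2NH is delivered by the hydrogen-bonded phenol to the only free position ortho to the hydroxyl, C3 of 1, which is activated by both oxygen substituents. Without acid the acetyl methyl group should not be aminomethylated.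

Step 2
Reactants: 2 1-{3-[(dimethylamino)methyl]-2-hydroxy-4-methoxyphenyl}ethanone
Product: 3 2-acetoxy-3-acetyl-6-methoxybenzyl acetate
Conditions: Ac2O, 110 °C
Reagents that add atoms: acetic anhydride, CC(=O)OC(C)=O
Why: Amine–acetate exchange of a phenolic Mannich base in hot acetic anhydride: N-acylation turns the amine into a leaving group that departs as N,N-dimethylacetamide and acetate takes its place. The phenol is acetylated at the same time, which protects the product from early quinone methide formation.

Step 3
Reactants: 3 2-acetoxy-3-acetyl-6-methoxybenzyl acetate
Product: 4 3-acetyl-2-hydroxy-6-methoxybenzyl acetate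
Conditions: NH4OAc, MeOH/H2O (4:1), rt
Reagents that add atoms: none
Why: Chemoselective solvolysis of an aryl acetate: the aryloxide, stabilised by the ortho-acetyl group, is a far better leaving group than a benzylic alkoxide, so buffered methanolysis at neutral pH should remove only the phenolic acetate. The freed phenol stays protonated and hydrogen-bonded to the ketone, which should keep the benzylic acetate from ionising.

Step 4
Reactants: 5 1-bromo-2-methylprop-1-ene; 6 chlorodimethylphenylsilane
Product: 8 dimethyl(2-methylprop-1-enyl)phenylsilane, via (2-methylprop-1-enyl)magnesium bromide 7 (not isolated)
Conditions: Mg, I2 (cat.), THF, reflux; then 6, 0 °C → rt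
Reagents that add atoms: none
Why: Grignard formation from the vinylic bromide followed by nucleophilic substitution at silicon. There is no stereochemical issue because the alkene terminus carries two methyl groups.

Step 5
Reactants: 4 3-acetyl-2-hydroxy-6-methoxybenzyl acetate; 8 dimethyl(2-methylprop-1-enyl)phenylsilane
Product: 10 (S)-1-[3-(dimethylphenylsilyl)-5-methoxy-2,2-dimethylchroman-8-yl]ethanone, via ortho-quinone methide 9 (not isolated)
Conditions: Cu(OTf)2 (10 mol%), 2,2'-isopropylidenebis(4-tert-butyl-2-oxazoline) (11 mol%, enantiomer chosen for the (S)-configuration at C3), 4 Å MS, CH2Cl2, −40 → 0 °C; slow addition of 4 to 8 (3 equiv)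
Reagents that add atoms: none
Why: Proposed new method: Cu(OTf)2 and the bis(oxazoline) bind 4 through the phenol oxygen and the acetyl oxygen, and loss of acetic acid gives the copper-bound ortho-quinone methide 9, held as a planar six-membered chelate on divalent copper. The silicon-bearing CH of 8 attacks the exocyclic methylene C4, because positive charge then builds on the tertiary carbon that is also β to silicon, and O1 closes on that carbon; the pyran ring thus forms by an asynchronous inverse-demand [4+2] cycloaddition (in the stepwise limit, six-membered closure of O1 onto the tertiary β-silyl cation), which restores the aromaticity of ring A. The closest known reaction types are bis(oxazoline)–copper-catalysed inverse-demand hetero-Diels–Alder reactions of chelating 1-oxadienes with enol ethers, catalytic asymmetric [4+2] reactions of ortho-quinone methides with electron-rich alkenes, and ipso attack of carbon electrophiles on vinylsilanes; the vinylsilane as 2π partner of a chelated quinone methide is the untested element. C3 is the only new stereocentre and is under catalyst control: the tert-butyl groups of the ligand block one face of the chelated heterodiene, and with the bulky silyl group turned away from the metal–ligand plane only one enantiotopic face of the alkene can bond to C4, so both face selectivity and a consistent exo preference are required. Regiochemistry rests on the β-silicon effect together with the gem-dimethyl terminus, which puts oxygen on C2 and silicon on C3, the reverse of what an enol ether would give. Chemoselectivity needs ring closure to be faster than attack of acetate or triflate on silicon, which would lead to the ring-opened prenyl phenol; the hindered dimethylphenylsilyl group, the chelate-held intramolecular oxygen nucleophile, low temperature and the absence of fluoride or free base are meant to secure this. Slow addition of 4 to excess 8 keeps the concentration of 9 low and so should limit its dimerisation.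

Step 6
Reactants: 10 (S)-1-[3-(dimethylphenylsilyl)-5-methoxy-2,2-dimethylchroman-8-yl]ethanone
Product: 12 (S)-1-(3-hydroxy-5-methoxy-2,2-dimethylchroman-8-yl)ethanone, via fluorosilane 11 (not isolated)
Conditions: HBF4·OEt2, CH2Cl2, −20 → 0 °C; then KF, KHCO3, 30% H2O2, THF/MeOH, rt
Reagents that add atoms: hydrogen peroxide, OO
Why: Fleming–Tamao oxidation: ipso-protonation of the phenyl group replaces it by fluoride, then hydroperoxide adds to silicon and C3 migrates from silicon to oxygen with retention, so the (S)-configuration of 10 is carried into 12. Nucleophilic peroxide under bicarbonate buffer is chosen because peracid or bromine variants would risk Baeyer–Villiger oxidation of the electron-rich aryl ketone and halogenation of ring A at C6. The acid stage is kept cold and short to limit β-elimination of the β-silyl ether.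

Step 7
Reactants: 12 (S)-1-(3-hydroxy-5-methoxy-2,2-dimethylchroman-8-yl)ethanone; 13 4-hydroxybenzaldehyde
Product: 14 (S,E)-1-(3-hydroxy-5-methoxy-2,2-dimethylchroman-8-yl)-3-(4-hydroxyphenyl)prop-2-en-1-one
Conditions: KOH (50% aq.), EtOH, rt; then aq. HCl to pH 5
Reagents that add atoms: none
Why: Claisen–Schmidt condensation: the potassium enolate of the methyl ketone adds to the aldehyde and E1cB dehydration gives the conjugated E-alkene as the thermodynamic isomer. Ring A has no free ortho-hydroxyl, so no flavanone can form, and C3 carries no acidic hydrogen, so the stereocentre is not at risk.

## Compound list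

1 | paeonol, 1-(2-hydroxy-4-methoxyphenyl)ethanone | CC(=O)c1ccc(OC)cc1O | starting material
2 | 1-{3-[(dimethylamino)methyl]-2-hydroxy-4-methoxyphenyl}ethanone | COc1ccc(C(C)=O)c(O)c1CN(C)C | intermediate
3 | 2-acetoxy-3-acetyl-6-methoxybenzyl acetate | COc1ccc(C(C)=O)c(OC(C)=O)c1COC(C)=O | intermediate
4 | 3-acetyl-2-hydroxy-6-methoxybenzyl acetate | COc1ccc(C(C)=O)c(O)c1COC(C)=O | intermediate
5 | 1-bromo-2-methylprop-1-ene | CC(C)=CBr | starting material
6 | chlorodimethylphenylsilane | C[Si](C)(Cl)c1ccccc1 | starting material
7 | (2-methylprop-1-enyl)magnesium bromide (formed in the flask, not isolated) | CC(C)=C[Mg]Br | intermediate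
8 | dimethyl(2-methylprop-1-enyl)phenylsilane | CC(C)=C[Si](C)(C)c1ccccc1 | intermediate
9 | ortho-quinone methide 2-acetyl-5-methoxy-6-methylidenecyclohexa-2,4-dien-1-one (copper-bound, not isolated) | C=C1C(=O)C(C(C)=O)=CC=C1OC | intermediate
10 | (S)-1-[3-(dimethylphenylsilyl)-5-methoxy-2,2-dimethylchroman-8-yl]ethanone | COc1ccc(C(C)=O)c2c1C[C@H]([Si](C)(C)c3ccccc3)C(C)(C)O2 | intermediate
11 | (S)-1-[3-(fluorodimethylsilyl)-5-methoxy-2,2-dimethylchroman-8-yl]ethanone (not isolated) | COc1ccc(C(C)=O)c2c1C[C@H]([Si](C)(C)F)C(C)(C)O2 | intermediate
12 | (S)-1-(3-hydroxy-5-methoxy-2,2-dimethylchroman-8-yl)ethanone | COc1ccc(C(C)=O)c2c1C[C@H](O)C(C)(C)O2 | intermediate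
13 | 4-hydroxybenzaldehyde | O=Cc1ccc(O)cc1 | starting material
14 | (S,E)-1-(3-hydroxy-5-methoxy-2,2-dimethylchroman-8-yl)-3-(4-hydroxyphenyl)prop-2-en-1-one | COc1ccc(C(=O)/C=C/c2ccc(O)cc2)c2c1C[C@H](O)C(C)(C)O2 | target

## Step count and least certain steps

Total: 7 steps. Longest linear sequence: 6 steps from 1 (steps 1, 2, 3, 5, 6, 7); step 4 is a one-step side branch.

**Step 5 (key step, proposed new method).** The most likely failure is loss of silicon outpacing ring closure, because acetate or triflate can attack silicon in the β-silyl cation faster than the copper-bound oxygen closes the ring. Further possible failures are poor discrimination of the alkene faces if the exo preference of the silyl group is weak, oligomerisation of the quinone methide, and acid-induced reopening of the product. The fallback uses known chemistry, sets out from 1 and comes back to the route at 12. 1 is O-alkylated with 3-chloro-3-methylbut-1-yne (K2CO3, KI, CuCl cat., acetone, reflux) to 1-[4-methoxy-2-(2-methylbut-3-yn-2-yloxy)phenyl]ethanone F1. Heating F1 in N,N-diethylaniline at about 180 °C should bring about propargyl Claisen rearrangement to the one free ortho position, a [1,5]-hydrogen shift and oxa-6π closure, giving 1-(5-methoxy-2,2-dimethyl-2H-chromen-8-yl)ethanone F2 (identical with A8). Asymmetric epoxidation with the (S,S)-configured (salen)MnCl complex N,N'-bis(3,5-di-tert-butylsalicylidene)-1,2-cyclohexanediaminomanganese chloride, mCPBA and N-methylmorpholine N-oxide in CH2Cl2 at −78 °C is expected, by analogy with simple 2,2-dimethylchromenes, to give (3S,4S)-8-acetyl-3,4-epoxy-5-methoxy-2,2-dimethylchroman F3 (identical with A9). Hydrogenolysis of the benzylic C4–O bond of F3 (H2, Pd/C, EtOAc) then gives 12.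

**Step 6.** The most likely failure is β-elimination during the acidic dephenylation: protonation at the acetyl or ether oxygen lets C2–O1 ionise with help from the anti C–Si bond, which opens the ring and destroys the stereocentre. Over-oxidation of the aryl ketone is a lesser risk. The fallback sets out from 10 and comes back to the route at 12. Bu4NF in THF is used deliberately to drive the same anti-elimination of the β-aryloxysilane cleanly to 1-[2-hydroxy-4-methoxy-3-(3-methylbut-2-enyl)phenyl]ethanone F4. Dehydrogenative cyclisation of F4 with DDQ in hot benzene gives the chromene F2, and from F2 the material follows the fallback of step 5 through F3 to 12. The stereocentre is then set by the epoxidation catalyst instead of by step 5; new material would be brought to F2 directly from 1.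

**Step 1.** The most likely failure is aminomethylation at C5 (para to the hydroxyl) or at both positions, because the chelated phenol directs less strongly than a free one. The fallback sets out from 1 and comes back to the route at 3. Boronate-templated ortho-hydroxymethylation with PhB(OH)2, paraformaldehyde and catalytic propionic acid in toluene, with azeotropic removal of water, can only reach the position ortho to the phenol and gives 1-(5-methoxy-2-phenyl-4H-1,3,2-benzodioxaborinin-8-yl)ethanone F5. Transesterification of F5 with propane-1,3-diol frees 1-[2-hydroxy-3-(hydroxymethyl)-4-methoxyphenyl]ethanone F6, and exhaustive acetylation of F6 (Ac2O, pyridine, DMAP) gives 3.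

**Step 7.** The most likely failure is slow or incomplete condensation, because the aldehyde is deactivated as its phenoxide in strong base, which leaves time for side reactions of the aldehyde and the enolate. The fallback sets out from 13 and comes back to the route at 14. 13 is protected with chloromethyl methyl ether and i-Pr2NEt as 4-(methoxymethoxy)benzaldehyde F7. F7 is condensed with 12 (KOH, EtOH, rt) to (S,E)-1-(3-hydroxy-5-methoxy-2,2-dimethylchroman-8-yl)-3-[4-(methoxymethoxy)phenyl]prop-2-en-1-one F8, and mild acid methanolysis of F8 (HCl cat., MeOH, 40 °C) gives 14.

## Further compounds

F1 | step 5 | 1-[4-methoxy-2-(2-methylbut-3-yn-2-yloxy)phenyl]ethanone | CC(=O)c1ccc(OC)cc1OC(C)(C)C#C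
F2 | step 5 | 1-(5-methoxy-2,2-dimethyl-2H-chromen-8-yl)ethanone | COc1ccc(C(C)=O)c2c1C=CC(C)(C)O2
F3 | step 5 | (3S,4S)-8-acetyl-3,4-epoxy-5-methoxy-2,2-dimethylchroman | COc1ccc(C(C)=O)c2c1[C@@H]3O[C@@H]3C(C)(C)O2
F4 | step 6 | 1-[2-hydroxy-4-methoxy-3-(3-methylbut-2-enyl)phenyl]ethanone | COc1ccc(C(C)=O)c(O)c1CC=C(C)C
F5 | step 1 | 1-(5-methoxy-2-phenyl-4H-1,3,2-benzodioxaborinin-8-yl)ethanone | COc1ccc(C(C)=O)c2c1COB(c3ccccc3)O2
F6 | step 1 | 1-[2-hydroxy-3-(hydroxymethyl)-4-methoxyphenyl]ethanone | COc1ccc(C(C)=O)c(O)c1CO
F7 | step 7 | 4-(methoxymethoxy)benzaldehyde | COCOc1ccc(C=O)cc1
F8 | step 7 | (S,E)-1-(3-hydroxy-5-methoxy-2,2-dimethylchroman-8-yl)-3-[4-(methoxymethoxy)phenyl]prop-2-en-1-one | COc1ccc(C(=O)/C=C/c2ccc(OCOC)cc2)c2c1C[C@H](O)C(C)(C)O2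
A1 | alternative 1 | (S)-8-bromo-5-methoxy-2,2-dimethylchroman-3-yl acetate | COc1ccc(Br)c2c1C[C@H](OC(C)=O)C(C)(C)O2
A2 | alternative 1 | 4-acetoxystyrene | C=Cc1ccc(OC(C)=O)cc1
A3 | alternative 1 | carbon monoxide | [C-]#[O+]
A4 | alternative 1 | (S,E)-4-[3-(3-acetoxy-5-methoxy-2,2-dimethylchroman-8-yl)-3-oxoprop-1-enyl]phenyl acetate | COc1ccc(C(=O)/C=C/c2ccc(OC(C)=O)cc2)c2c1C[C@H](OC(C)=O)C(C)(C)O2
A5 | alternative 2 | (S,E)-5-(tert-butyldimethylsilyloxy)-1-diazohex-3-en-2-one | [N-]=[N+]=CC(=O)/C=C/[C@H](C)O[Si](C)(C)C(C)(C)C
A6 | alternative 2 | (S)-4-(3-methoxyprop-2-ynyl)-2,2,5,5-tetramethyl-1,3-dioxolane | COC#CC[C@@H]1OC(C)(C)OC1(C)C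
A7 | alternative 2 | 6-[(S)-1-(tert-butyldimethylsilyloxy)ethyl]-3-methoxy-2-{[(S)-2,2,5,5-tetramethyl-1,3-dioxolan-4-yl]methyl}phenol | COc1ccc([C@H](C)O[Si](C)(C)C(C)(C)C)c(O)c1C[C@@H]2OC(C)(C)OC2(C)C
A8 | alternative 3 | 1-(5-methoxy-2,2-dimethyl-2H-chromen-8-yl)ethanone | COc1ccc(C(C)=O)c2c1C=CC(C)(C)O2
A9 | alternative 3 | (3S,4S)-8-acetyl-3,4-epoxy-5-methoxy-2,2-dimethylchroman | COc1ccc(C(C)=O)c2c1[C@@H]3O[C@@H]3C(C)(C)O2
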